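**Strategy.** Ring A (C1–C5, C10; ent-kaurane numbering) is cut across C2–C3 and C5–C10 into two three-carbon units. A Wittig olefination/6π-electrocyclization cascade joins an allylic ylide (C3–C4–C5 carrying both carboxyl carbons C19 and C6) to a β,β-disubstituted enal (C2–C1–C10 with the C20 methyl and a bought (R)-glycerate dioxolane as masked C9). This closes the ring and creates quaternary C10 in one operation. It exploits the vicinal C4/C5 carboxyls: the C19 ester sits at the triene 2-position and accelerates closure. C10 then relays to C4/C5 (trianion methylation–protonation), C8/C9 (Diels–Alder) and C13 (Conia-ene).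

Key step: step 7

Remark: atom labels follow ent-kaurane numbering of the target (C18 methyl and C19 acid on C4, C6 acid on C5, C20 methyl on C10, C7 aldehyde on C8, ring C = C8, C9, C11–C14, ring D = C8, C13–C16, C17 = exocyclic methylene). Pent-4-ynal and methyl (R)-2,2-dimethyl-1,3-dioxolane-4-carboxylate are taken as commercial.

Step 1
Reactants: 1 dimethyl itaconate
Product: 3 dimethyl 2-(bromomethyl)fumarate, via dibromide 2 (not isolated)
Conditions: Br2, CH2Cl2, 0 °C → rt; then Et3N, Et2O, 0 °C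
Reagents that add atoms: bromine, BrBr
Why: Bromine addition to the 1,1-disubstituted alkene and E2 loss of HBr through the acidic C–H next to the ester should give the conjugated allylic bromide (bromination–dehydrobromination).

Step 2
Reactants: 3 dimethyl 2-(bromomethyl)fumarate
Product: 4 [(2Z)-2,3-bis(methoxycarbonyl)prop-2-en-1-yl]triphenylphosphonium bromide
Conditions: PPh3, toluene, rt
Reagents that add atoms: triphenylphosphine, c1ccc(cc1)P(c1ccccc1)c1ccccc1
Why: SN2 quaternization of the primary allylic bromide should give the phosphonium salt.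

Step 3
Reactants: 5 methyl (R)-2,2-dimethyl-1,3-dioxolane-4-carboxylate
Product: 7 1-[(4R)-2,2-dimethyl-1,3-dioxolan-4-yl]ethan-1-one, via Weinreb amide 6 (not isolated)
Conditions: MeNH(OMe)·HCl, i-PrMgCl, THF, −20 °C; then MeMgBr, 0 °C
Reagents that add atoms: methylmagnesium bromide, C[Mg]Br
Why: In situ Weinreb amide formation and a single Grignard addition through the stable chelate should give the methyl ketone without touching the α-alkoxy stereocentre (Weinreb ketone synthesis).

Step 4
Reactants: 7 1-[(4R)-2,2-dimethyl-1,3-dioxolan-4-yl]ethan-1-one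
Product: 8 ethyl (2E)-3-[(4S)-2,2-dimethyl-1,3-dioxolan-4-yl]but-2-enoate
Conditions: Ph3P=CHCO2Et, toluene, 90 °C
Reagents that add atoms: ethyl (triphenylphosphoranylidene)acetate, CCOC(=O)C=P(c1ccccc1)(c1ccccc1)c1ccccc1
Why: Wittig olefination of the activated α-alkoxy ketone with a stabilized ylide under neutral conditions should give mainly the E-enoate (dioxolanyl trans to the ester) without epimerization; the descriptor changes from R to S only through a priority change.

Step 5
Reactants: 8 ethyl (2E)-3-[(4S)-2,2-dimethyl-1,3-dioxolan-4-yl]but-2-enoate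
Product: 9 (2E)-3-[(4S)-2,2-dimethyl-1,3-dioxolan-4-yl]but-2-en-1-ol
Conditions: DIBAL-H, CH2Cl2, −78 °C
Reagents that add atoms: none
Why: 1,2-Reduction of the conjugated ester by DIBAL-H should give the allylic alcohol and leave the acetonide intact.

Step 6
Reactants: 9 (2E)-3-[(4S)-2,2-dimethyl-1,3-dioxolan-4-yl]but-2-en-1-ol
Product: 10 (2E)-3-[(4S)-2,2-dimethyl-1,3-dioxolan-4-yl]but-2-enal
Conditions: MnO2, CH2Cl2, rt
Reagents that add atoms: none
Why: Selective allylic oxidation with MnO2 should give the E-enal without over-oxidation.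

Step 7
Reactants: 4 [(2Z)-2,3-bis(methoxycarbonyl)prop-2-en-1-yl]triphenylphosphonium bromide, 10 (2E)-3-[(4S)-2,2-dimethyl-1,3-dioxolan-4-yl]but-2-enal
Product: 13 dimethyl (5R,6R)-5-[(4S)-2,2-dimethyl-1,3-dioxolan-4-yl]-5-methylcyclohexa-1,3-diene-1,6-dicarboxylate, via ylide 11 (not isolated), via triene 12 (not isolated)
Conditions: NaHMDS, THF, −78 °C; then 10, −78 °C → rt; then toluene, I2 (5 mol %), 80 °C
Reagents that add atoms: none
Why: Ylide 11 olefinates the aldehyde of 10 (Wittig) to the 1,3,5-hexatriene 12, whose C2=C3 (Z)-isomer undergoes thermal disrotatory 6π-electrocyclization to form the C5–C10 σ-bond; catalytic iodine equilibrates the olefin geometries so that the material should drain through the fastest-closing isomer (at C10 methyl inside, dioxolanyl outside). The closest known reaction type is the tandem Wittig olefination/6π-electrocyclization, that is the cyclohexadiene annulation of an allylidenephosphorane with an enal. Ring A is closed in the electrocyclic (6π, disrotatory) mode, the olefination having supplied the C2=C3 bond of the same ring. C10 is controlled by the dioxolane stereocentre through the helical sense of closure (inside-alkoxy model: ring C–O towards C1, ring CH2 anti to the forming bond, H towards the methyl); C5 follows from disrotation (CO2Me cis to the dioxolanyl group) and is reset in step 11. The step needs torquoselectivity and must outrun a [1,7]-hydrogen shift from the inside methyl; the C19 ester on C4 (triene 2-position) lowers the barrier of closure and the allylic C–O stereocentre supplies the facial bias.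

Step 8
Reactants: 13 dimethyl (5R,6R)-5-[(4S)-2,2-dimethyl-1,3-dioxolan-4-yl]-5-methylcyclohexa-1,3-diene-1,6-dicarboxylate
Product: 14 dimethyl (1S,2S,3R)-3-[(4S)-2,2-dimethyl-1,3-dioxolan-4-yl]-3-methylcyclohexane-1,2-dicarboxylate
Conditions: H2 (1 atm), Pd/C, EtOAc, rt
Reagents that add atoms: none
Why: Heterogeneous hydrogenation should saturate both ring alkenes from the face opposite the dioxolanyl group (all-cis isomer expected); C4 and C5 need not be controlled because both are erased in step 11.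

Step 9
Reactants: 14 dimethyl (1S,2S,3R)-3-[(4S)-2,2-dimethyl-1,3-dioxolan-4-yl]-3-methylcyclohexane-1,2-dicarboxylate
Product: 15 dimethyl (1S,2S,3R)-3-formyl-3-methylcyclohexane-1,2-dicarboxylate
Conditions: H5IO6, EtOAc, rt
Reagents that add atoms: none
Why: Periodic acid should cleave the acetonide and the liberated 1,2-diol in one pot (glycol cleavage), turning the spent stereocentre into the C9 aldehyde.

Step 10
Reactants: 15 dimethyl (1S,2S,3R)-3-formyl-3-methylcyclohexane-1,2-dicarboxylate
Product: 16 dimethyl (1S,2S,3R)-3-ethynyl-3-methylcyclohexane-1,2-dicarboxylate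
Conditions: Ohira–Bestmann reagent, K2CO3, MeOH, 0 °C → rt
Reagents that add atoms: dimethyl (1-diazo-2-oxopropyl)phosphonate, COP(=O)(OC)C(=[N+]=[N-])C(C)=O
Why: Seyferth–Gilbert homologation should convert the neopentyl aldehyde into the terminal alkyne C9≡C11, the slim sp substituent that step 11 requires.

Step 11
Reactants: 16 dimethyl (1S,2S,3R)-3-ethynyl-3-methylcyclohexane-1,2-dicarboxylate
Product: 18 dimethyl (1R,2S,3R)-3-ethynyl-1,3-dimethylcyclohexane-1,2-dicarboxylate, via trilithium trianion 17 (not isolated)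
Conditions: LDA (3.5 equiv), THF, −78 → −30 °C; MeI (1.05 equiv), −78 °C; then AcOH, −78 °C
Reagents that add atoms: iodomethane, CI
Why: In the acetylide/vicinal bis(ester enolate) 17, A(1,3) strain should keep the alkynyl group equatorial and the C20 methyl axial, so MeI alkylates the less hindered C4 enolate anti to that methyl (C19 ester axial, cis to C20) and the C5 enolate is then protonated axially, anti to both axial groups (alkylation of a vicinal diester dianion).

Step 12
Reactants: 18 dimethyl (1R,2S,3R)-3-ethynyl-1,3-dimethylcyclohexane-1,2-dicarboxylate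
Product: 20 dimethyl (1R,2S,3S)-1,3-dimethyl-3-[(1E)-3-oxobut-1-en-1-yl]cyclohexane-1,2-dicarboxylate, via alkenylzirconocene 19 (not isolated)
Conditions: Cp2Zr(H)Cl, CH2Cl2, rt; then AcCl, CuBr·SMe2 (10 mol %), 0 °C → rt
Reagents that add atoms: acetyl chloride, CC(Cl)=O
Why: Syn, terminal-selective hydrozirconation of the alkyne and copper-catalysed acylation of the alkenylzirconocene should give the E-enone (hydrozirconation/acylation).

Step 13
Reactants: 20 dimethyl (1R,2S,3S)-1,3-dimethyl-3-[(1E)-3-oxobut-1-en-1-yl]cyclohexane-1,2-dicarboxylate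
Product: 21 dimethyl (1R,2S,3S)-1,3-dimethyl-3-{(1E)-3-[(triisopropylsilyl)oxy]buta-1,3-dien-1-yl}cyclohexane-1,2-dicarboxylate
Conditions: TIPSOTf, Et3N, CH2Cl2, 0 °C
Reagents that add atoms: triisopropylsilyl triflate, CC(C)[Si](OS(=O)(=O)C(F)(F)F)(C(C)C)C(C)C
Why: Soft enolization of the methyl ketone, whose only acidic protons are on the methyl group, should give the 2-silyloxy-1,3-diene.

Step 14
Reactants: 22 pent-4-ynal
Product: 23 2-methylidenepent-4-ynal
Conditions: aq. CH2O, pyrrolidine (10 mol %), EtCO2H (10 mol %), i-PrOH, 45 °C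
Reagents that add atoms: formaldehyde, C=O
Why: Amine-catalysed Mannich condensation with formaldehyde followed by elimination should give the 2-substituted acrolein (organocatalytic α-methylenation of an aldehyde).

Step 15
Reactants: 21 dimethyl (1R,2S,3S)-1,3-dimethyl-3-{(1E)-3-[(triisopropylsilyl)oxy]buta-1,3-dien-1-yl}cyclohexane-1,2-dicarboxylate, 23 2-methylidenepent-4-ynal
Product: 25 dimethyl (1R,2S,3S)-3-[(1S,2R)-2-formyl-5-oxo-2-(prop-2-yn-1-yl)cyclohexyl]-1,3-dimethylcyclohexane-1,2-dicarboxylate, via silyl enol ether cycloadduct 24 (not isolated)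
Conditions: (S)-o-tolyl-CBS oxazaborolidine·Tf2NH (20 mol %), CH2Cl2, −78 → −40 °C; then 2 M HCl, THF, rt
Reagents that add atoms: none
Why: In this Lewis-acid-catalysed Diels–Alder reaction the nucleophilic diene terminus C13 should bond to the acrolein β-carbon C14 and C9 to C8, the endo formyl group placing C7 cis to ring A; the catalyst selects the enal face (C8; sense assigned by analogy with other 2-substituted acroleins) and is expected to be reinforced by attack on the diene face anti to C5 with the C20 methyl outside (C9), and the acid work-up unmasks the C12 ketone.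

Step 16
Reactants: 25 dimethyl (1R,2S,3S)-3-[(1S,2R)-2-formyl-5-oxo-2-(prop-2-yn-1-yl)cyclohexyl]-1,3-dimethylcyclohexane-1,2-dicarboxylate
Product: 26 dimethyl (1R,2S,3S)-3-[(1R,2S,5R)-1-formyl-6-methylidene-4-oxobicyclo[3.2.1]octan-2-yl]-1,3-dimethylcyclohexane-1,2-dicarboxylate
Conditions: pyrrolidine (0.2 equiv), Cu(OTf)2 (0.1 equiv), PPh3 (0.2 equiv), MeOH, 50 °C
Reagents that add atoms: none
Why: Reversible enamine formation and copper activation of the alkyne should give a 5-exo-dig Conia-ene cyclization from the less hindered α-carbon C13 onto the axial propargyl group, closing ring D with the exocyclic methylene; C13 is fixed by the bridge.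

Step 17
Reactants: 26 dimethyl (1R,2S,3S)-3-[(1R,2S,5R)-1-formyl-6-methylidene-4-oxobicyclo[3.2.1]octan-2-yl]-1,3-dimethylcyclohexane-1,2-dicarboxylate
Product: 27 (1R,2S,3S)-3-[(1R,2S,5R)-1-formyl-6-methylidene-4-oxobicyclo[3.2.1]octan-2-yl]-1,3-dimethylcyclohexane-1,2-dicarboxylic acid
Conditions: n-PrSLi, HMPA, rt; then 1 M HCl, 0 °C
Reagents that add atoms: none
Why: SN2 demethylation by thiolate at the unhindered methyl carbons should cleave both hindered methyl esters without attack at the acyl carbons, the non-enolizable aldehyde, the ketone or the 1,1-disubstituted alkene (nucleophilic ester dealkylation).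

**Compound list**

1 | dimethyl itaconate | C=C(CC(=O)OC)C(=O)OC | starting material
2 | dimethyl 2-bromo-2-(bromomethyl)butanedioate (racemic) | COC(=O)CC(Br)(CBr)C(=O)OC | intermediate
3 | dimethyl 2-(bromomethyl)fumarate | COC(=O)/C=C(\CBr)C(=O)OC | intermediate
4 | [(2Z)-2,3-bis(methoxycarbonyl)prop-2-en-1-yl]triphenylphosphonium bromide | COC(=O)/C=C(\C[P+](c1ccccc1)(c1ccccc1)c1ccccc1)C(=O)OC.[Br-] | intermediate
5 | methyl (R)-2,2-dimethyl-1,3-dioxolane-4-carboxylate | COC(=O)[C@H]1COC(C)(C)O1 | starting material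
6 | (4R)-N-methoxy-N,2,2-trimethyl-1,3-dioxolane-4-carboxamide | CON(C)C(=O)[C@H]1COC(C)(C)O1 | intermediate
7 | 1-[(4R)-2,2-dimethyl-1,3-dioxolan-4-yl]ethan-1-one | CC(=O)[C@H]1COC(C)(C)O1 | intermediate
8 | ethyl (2E)-3-[(4S)-2,2-dimethyl-1,3-dioxolan-4-yl]but-2-enoate | CCOC(=O)/C=C(\C)[C@H]1COC(C)(C)O1 | intermediate
9 | (2E)-3-[(4S)-2,2-dimethyl-1,3-dioxolan-4-yl]but-2-en-1-ol | OC/C=C(\C)[C@H]1COC(C)(C)O1 | intermediate
10 | (2E)-3-[(4S)-2,2-dimethyl-1,3-dioxolan-4-yl]but-2-enal | O=C/C=C(\C)[C@H]1COC(C)(C)O1 | intermediate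
11 | dimethyl 2-[(triphenylphosphoranylidene)methyl]fumarate (ylide) | COC(=O)/C=C(\C=P(c1ccccc1)(c1ccccc1)c1ccccc1)C(=O)OC | intermediate
12 | dimethyl (2Z)-2-{(1Z,3E)-4-[(4S)-2,2-dimethyl-1,3-dioxolan-4-yl]penta-1,3-dien-1-yl}but-2-enedioate (reactive triene isomer) | COC(=O)/C=C(C(=O)OC)/C=C\C=C(/C)\[C@H]1COC(C)(C)O1 | intermediate
13 | dimethyl (5R,6R)-5-[(4S)-2,2-dimethyl-1,3-dioxolan-4-yl]-5-methylcyclohexa-1,3-diene-1,6-dicarboxylate | CC1(C)OC[C@@H](O1)[C@]2(C)C=CC=C(C(=O)OC)[C@@H]2C(=O)OC | intermediate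
14 | dimethyl (1S,2S,3R)-3-[(4S)-2,2-dimethyl-1,3-dioxolan-4-yl]-3-methylcyclohexane-1,2-dicarboxylate | CC1(C)OC[C@@H](O1)[C@]2(C)CCC[C@H](C(=O)OC)[C@@H]2C(=O)OC | intermediate
15 | dimethyl (1S,2S,3R)-3-formyl-3-methylcyclohexane-1,2-dicarboxylate | O=C[C@]1(C)CCC[C@H](C(=O)OC)[C@@H]1C(=O)OC | intermediate
16 | dimethyl (1S,2S,3R)-3-ethynyl-3-methylcyclohexane-1,2-dicarboxylate | C#C[C@]1(C)CCC[C@H](C(=O)OC)[C@@H]1C(=O)OC | intermediate
17 | trilithium acetylide/bis(ester enolate) of 16 | [Li+].[Li+].[Li+].[C-]#C[C@]1(C)CCCC(=C([O-])OC)C1=C([O-])OC | intermediate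
18 | dimethyl (1R,2S,3R)-3-ethynyl-1,3-dimethylcyclohexane-1,2-dicarboxylate | C#C[C@]1(C)CCC[C@@](C)(C(=O)OC)[C@H]1C(=O)OC | intermediate
19 | (E)-alkenyl(chloro)zirconocene from 18 | Cl[Zr](/C=C/[C@]1(C)CCC[C@@](C)(C(=O)OC)[C@H]1C(=O)OC)(C1C=CC=C1)C1C=CC=C1 | intermediate
20 | dimethyl (1R,2S,3S)-1,3-dimethyl-3-[(1E)-3-oxobut-1-en-1-yl]cyclohexane-1,2-dicarboxylate | CC(=O)/C=C/[C@]1(C)CCC[C@@](C)(C(=O)OC)[C@H]1C(=O)OC | intermediate
21 | dimethyl (1R,2S,3S)-1,3-dimethyl-3-{(1E)-3-[(triisopropylsilyl)oxy]buta-1,3-dien-1-yl}cyclohexane-1,2-dicarboxylate | C=C(O[Si](C(C)C)(C(C)C)C(C)C)/C=C/[C@]1(C)CCC[C@@](C)(C(=O)OC)[C@H]1C(=O)OC | intermediate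
22 | pent-4-ynal | C#CCCC=O | starting material
23 | 2-methylidenepent-4-ynal | C=C(CC#C)C=O | intermediate
24 | dimethyl (1R,2S,3S)-3-{(1S,6R)-6-formyl-6-(prop-2-yn-1-yl)-3-[(triisopropylsilyl)oxy]cyclohex-2-en-1-yl}-1,3-dimethylcyclohexane-1,2-dicarboxylate | O=C[C@@]1(CC#C)CCC(O[Si](C(C)C)(C(C)C)C(C)C)=C[C@H]1[C@]1(C)CCC[C@@](C)(C(=O)OC)[C@H]1C(=O)OC | intermediate
25 | dimethyl (1R,2S,3S)-3-[(1S,2R)-2-formyl-5-oxo-2-(prop-2-yn-1-yl)cyclohexyl]-1,3-dimethylcyclohexane-1,2-dicarboxylate | O=C[C@@]1(CC#C)CCC(=O)C[C@H]1[C@]1(C)CCC[C@@](C)(C(=O)OC)[C@H]1C(=O)OC | intermediate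
26 | dimethyl (1R,2S,3S)-3-[(1R,2S,5R)-1-formyl-6-methylidene-4-oxobicyclo[3.2.1]octan-2-yl]-1,3-dimethylcyclohexane-1,2-dicarboxylate | C=C1C[C@]2(C=O)C[C@H]1C(=O)C[C@H]2[C@]1(C)CCC[C@@](C)(C(=O)OC)[C@H]1C(=O)OC | intermediate
27 | (1R,2S,3S)-3-[(1R,2S,5R)-1-formyl-6-methylidene-4-oxobicyclo[3.2.1]octan-2-yl]-1,3-dimethylcyclohexane-1,2-dicarboxylic acid (CNP0320711.1) | C=C1C[C@]2(C=O)C[C@H]1C(=O)C[C@H]2[C@]1(C)CCC[C@@](C)(C(=O)O)[C@H]1C(=O)O | target

**Step count.** 17 steps in total. The longest linear sequence is 14 steps (5 → 27 through steps 3–13 and 15–17).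

**Steps most likely to fail**

Step 7. The central C2=C3 olefin may not equilibrate cleanly to the Z-isomer, a [1,7]-hydrogen shift from the inside methyl may compete with ring closure, and the facial (torquo)selectivity at C10 may be insufficient. The fallback sets out from 3 and 10 and comes back at 13. Arbuzov reaction of 3 with P(OEt)3 would give the phosphonate dimethyl 2-[(diethoxyphosphoryl)methyl]fumarate F1. Horner–Wadsworth–Emmons olefination of 10 with F1 (NaH, THF, 0 °C) would give the isolable all-E triene dimethyl (2E)-2-{(1E,3E)-4-[(4S)-2,2-dimethyl-1,3-dioxolan-4-yl]penta-1,3-dien-1-yl}but-2-enedioate F2. F2 would then be irradiated at 365 nm with benzophenone as triplet sensitizer (toluene, 40 °C), so that the photogenerated Z-isomer closes thermally at low temperature to 13.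

Step 11. Triple deprotonation may be incomplete, methylation may occur at C5 or at the acetylide carbon, and facial selectivity may erode. The fallback sets out from 16 and comes back at 18. C-silylation of the alkyne (LiHMDS, TMSCl, THF, −78 °C) would give dimethyl (1S,2S,3R)-3-methyl-3-[(trimethylsilyl)ethynyl]cyclohexane-1,2-dicarboxylate F3. Its vicinal diester dianion (LDA 2.3 equiv, THF, −78 → −30 °C) would be methylated with MeI and protonated with AcOH to give dimethyl (1R,2S,3R)-1,3-dimethyl-3-[(trimethylsilyl)ethynyl]cyclohexane-1,2-dicarboxylate F4. K2CO3 in MeOH would remove the silyl group to give 18.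

Step 15. The hindered diene may react sluggishly with the α-substituted acrolein, and diastereofacial or endo selectivity may be poor. The fallback sets out from 21 and comes back at 24. A Diels–Alder reaction of 21 with acrolein (Me2AlCl, CH2Cl2, −78 °C) needs to control only C9 through the diene face. It would give dimethyl (1R,2S,3S)-3-{(1R,6S)-6-formyl-3-[(triisopropylsilyl)oxy]cyclohex-2-en-1-yl}-1,3-dimethylcyclohexane-1,2-dicarboxylate F5. Deprotonation at C8 (KHMDS, THF, −78 °C) and C-alkylation with propargyl bromide trans to the bulky C9 substituent would give 24, which is hydrolysed to 25 as in step 15.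

**Further compounds**

F1 | step 7 | dimethyl 2-[(diethoxyphosphoryl)methyl]fumarate | COC(=O)/C=C(\CP(=O)(OCC)OCC)C(=O)OC
F2 | step 7 | dimethyl (2E)-2-{(1E,3E)-4-[(4S)-2,2-dimethyl-1,3-dioxolan-4-yl]penta-1,3-dien-1-yl}but-2-enedioate | COC(=O)/C=C(\C=C\C=C(/C)[C@H]1COC(C)(C)O1)C(=O)OC
F3 | step 11 | dimethyl (1S,2S,3R)-3-methyl-3-[(trimethylsilyl)ethynyl]cyclohexane-1,2-dicarboxylate | C[Si](C)(C)C#C[C@]1(C)CCC[C@H](C(=O)OC)[C@@H]1C(=O)OC
F4 | step 11 | dimethyl (1R,2S,3R)-1,3-dimethyl-3-[(trimethylsilyl)ethynyl]cyclohexane-1,2-dicarboxylate | C[Si](C)(C)C#C[C@]1(C)CCC[C@@](C)(C(=O)OC)[C@H]1C(=O)OC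
F5 | step 15 | dimethyl (1R,2S,3S)-3-{(1R,6S)-6-formyl-3-[(triisopropylsilyl)oxy]cyclohex-2-en-1-yl}-1,3-dimethylcyclohexane-1,2-dicarboxylate | O=C[C@H]1CCC(O[Si](C(C)C)(C(C)C)C(C)C)=C[C@H]1[C@]1(C)CCC[C@@](C)(C(=O)OC)[C@H]1C(=O)OC
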